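**Retrosynthetic overview**

1. The target is read as the (3S,4R,5R)-oxolan-3-ol with aryl and CH2OH cis on the oxolane and a cis-(2R,3R)-dihydrobenzofuran. It comes from silyl ether 23 by global desilylation, 23 from spiro-epoxide 20 by copper-catalysed opening at the oxirane CH2 with a guaiacyl Grignard reagent, and 20 from 4-methylideneoxolane 19 by face-selective epoxidation.
2. 19 (numbering: O1, C2 aryl, C3 CH2OTBS, C4 methylidene, C5 H2) comes from aldehyde 12 and allylboronate 17 in one pot: asymmetric allylboration makes the C2–C3 bond and both CH stereocentres, then an allylpalladium etherification closes the oxolane at the O1–C5 (O–CH2) bond.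
3. Enabling feature: the carbinol carbon C4 of the oxolane carries two CH2 groups, ring C5H2 bound to O1 and the exocyclic CH2 bound to the guaiacyl ring. C4 is therefore the central carbon of a 2-substituted allyl unit with equivalent CH2 termini, so C3, C4, C5 and the benzylic CH2 all come from one 2-(oxymethyl)allyl reagent. The benzylic C2–O bond is never broken after it is set, which protects the less stable 2,3-cis oxolane.
4. 12 comes from aryldiazoacetate 7 (built from vanillin and 4-bromo-2-methoxyphenol) by enantioselective rhodium-carbenoid 1,5-C–H insertion, which forms the cis-dihydrofuran ring. 17 comes from 4-silyloxybut-2-yn-1-ol 13 by trans-hydrostannation, iodination and one-carbon homologation with bis(boryl)methane.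
5. Ring order: dihydrofuran ring of the benzofuran (step 6), then the oxolane (step 14); the oxirane of 20 is a temporary ring, opened in step 17.

Key step: step 14

Remark: the senses of induction of Rh2(S-PTTL)4 (step 6) and of (R)-TRIP (step 14) are assigned by analogy with the closest known substrates; should either prove opposite, the mirror-image catalyst is used.

Abbreviations: TIPS = triisopropylsilyl; TBS = tert-butyldimethylsilyl; Bpin = 4,4,5,5-tetramethyl-1,3,2-dioxaborolan-2-yl; (R)-TRIP = (R)-3,3'-bis(2,4,6-triisopropylphenyl)-1,1'-binaphthyl-2,2'-diyl hydrogen phosphate; ArA = (2R,3R)-3-{[(tert-butyldimethylsilyl)oxy]methyl}-7-methoxy-2-{3-methoxy-4-[(triisopropylsilyl)oxy]phenyl}-2,3-dihydro-1-benzofuran-5-yl.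

**Route**

Step 1
Reactants: 1 vanillin (4-hydroxy-3-methoxybenzaldehyde)
Product: 2 3-methoxy-4-[(triisopropylsilyl)oxy]benzaldehyde
Conditions: TIPSCl, imidazole, DMF, 25 °C
Reagents that add atoms: chlorotri(propan-2-yl)silane (TIPSCl), CC(C)[Si](Cl)(C(C)C)C(C)C
Why: Imidazole-promoted O-silylation of the phenol; the hindered aryl silyl ether should survive the organometallic, hydride and mildly basic steps and fall to fluoride at the end.

Step 2
Reactants: 2 3-methoxy-4-[(triisopropylsilyl)oxy]benzaldehyde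
Product: 3 {3-methoxy-4-[(triisopropylsilyl)oxy]phenyl}methanol
Conditions: NaBH4, THF/MeOH, 0 °C
Reagents that add atoms: none
Why: Borohydride reduction of an aryl aldehyde to the benzylic alcohol, with no effect on the aryl silyl ether at 0 °C.

Step 3
Reactants: 4 4-bromo-2-methoxyphenol
Product: 5 4-bromo-2-iodo-6-methoxyphenol
Conditions: I2, NaHCO3, THF/H2O, 0 → 25 °C
Reagents that add atoms: iodine, II
Why: Electrophilic aromatic iodination of the phenoxide; the para position is blocked by bromine, so iodine should enter the free position ortho to oxygen.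

Step 4
Reactants: 5 4-bromo-2-iodo-6-methoxyphenol; 3 {3-methoxy-4-[(triisopropylsilyl)oxy]phenyl}methanol
Product: 6 5-bromo-1-iodo-3-methoxy-2-({3-methoxy-4-[(triisopropylsilyl)oxy]phenyl}methoxy)benzene
Conditions: PPh3, DIAD, THF, 0 → 25 °C
Reagents that add atoms: none
Why: Mitsunobu etherification of the acidic phenol with the primary benzylic alcohol under neutral conditions, which avoids a labile 4-silyloxybenzyl halide and carbonate bases that would cleave the aryl silyl ether.

Step 5
Reactants: 6 5-bromo-1-iodo-3-methoxy-2-({3-methoxy-4-[(triisopropylsilyl)oxy]phenyl}methoxy)benzene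
Product: 7 ethyl 2-[5-bromo-3-methoxy-2-({3-methoxy-4-[(triisopropylsilyl)oxy]phenyl}methoxy)phenyl]-2-diazoacetate
Conditions: ethyl diazoacetate, Pd(PPh3)4 (5 mol%), Ag2CO3 (0.5 equiv), Et3N, PhMe, 25 °C
Reagents that add atoms: ethyl diazoacetate, CCOC(=O)C=[N+]=[N-]
Why: Palladium-catalysed cross-coupling of an aryl iodide with the C–H bond of ethyl diazoacetate, which keeps the diazo group; at room temperature zerovalent palladium should insert into C–I and leave C–Br alone.

Step 6
Reactants: 7 ethyl 2-[5-bromo-3-methoxy-2-({3-methoxy-4-[(triisopropylsilyl)oxy]phenyl}methoxy)phenyl]-2-diazoacetate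
Product: 8 ethyl (2R,3S)-5-bromo-7-methoxy-2-{3-methoxy-4-[(triisopropylsilyl)oxy]phenyl}-2,3-dihydro-1-benzofuran-3-carboxylate (2,3-cis)
Conditions: Rh2(S-PTTL)4 [dirhodium tetrakis(N-phthaloyl-(S)-tert-leucinate)] (1 mol%), PhMe, −60 °C
Reagents that add atoms: none
Why: Enantioselective intramolecular 1,5-C–H insertion of the donor/acceptor rhodium carbenoid into the ether-activated benzylic C–H bond closes the dihydrofuran ring; this catalyst class delivers 2-aryl-2,3-dihydrobenzofuran-3-carboxylates as the kinetic cis isomers, and its chiral pocket sets C2 and C3 in the same event.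

Step 7
Reactants: 8 ethyl (2R,3S)-5-bromo-7-methoxy-2-{3-methoxy-4-[(triisopropylsilyl)oxy]phenyl}-2,3-dihydro-1-benzofuran-3-carboxylate
Product: 9 [(2R,3R)-5-bromo-7-methoxy-2-{3-methoxy-4-[(triisopropylsilyl)oxy]phenyl}-2,3-dihydro-1-benzofuran-3-yl]methanol (2,3-cis)
Conditions: i-Bu2AlH (3 equiv), CH2Cl2, −78 → −20 °C; aq. potassium sodium tartrate
Reagents that add atoms: none
Why: Non-basic hydride reduction of the ester to the primary alcohol, so the C3 centre (α to the ester, β to the aryloxy group) is never enolised and the cis relationship should be kept.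

Step 8
Reactants: 9 [(2R,3R)-5-bromo-7-methoxy-2-{3-methoxy-4-[(triisopropylsilyl)oxy]phenyl}-2,3-dihydro-1-benzofuran-3-yl]methanol
Product: 10 (2R,3R)-5-bromo-3-{[(tert-butyldimethylsilyl)oxy]methyl}-7-methoxy-2-{3-methoxy-4-[(triisopropylsilyl)oxy]phenyl}-2,3-dihydro-1-benzofuran
Conditions: TBSCl, imidazole, DMF, 25 °C
Reagents that add atoms: tert-butyl(chloro)dimethylsilane (TBSCl), CC(C)(C)[Si](C)(C)Cl
Why: Standard silylation of the primary alcohol, which removes the only acidic proton before the organolithium step.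

Step 9
Reactants: 10 (2R,3R)-5-bromo-3-{[(tert-butyldimethylsilyl)oxy]methyl}-7-methoxy-2-{3-methoxy-4-[(triisopropylsilyl)oxy]phenyl}-2,3-dihydro-1-benzofuran
Product: 12 (2R,3R)-3-{[(tert-butyldimethylsilyl)oxy]methyl}-7-methoxy-2-{3-methoxy-4-[(triisopropylsilyl)oxy]phenyl}-2,3-dihydro-1-benzofuran-5-carbaldehyde (ArA–CHO), via aryllithium 11 (not isolated)
Conditions: n-BuLi (1.1 equiv), THF, −78 °C; DMF; aq. NH4Cl
Reagents that add atoms: N,N-dimethylformamide, CN(C)C=O
Why: Bromine–lithium exchange followed by Bouveault formylation; the exchange is much faster than deprotonation at −78 °C and no acid is used, so both dihydrofuran stereocentres should be untouched.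

Step 10
Reactants: 13 4-[(tert-butyldimethylsilyl)oxy]but-2-yn-1-ol
Product: 14 (2Z)-4-[(tert-butyldimethylsilyl)oxy]-2-(tributylstannyl)but-2-en-1-ol
Conditions: Bu3SnH (1.1 equiv), [Cp*RuCl]4 (1.25 mol%), CH2Cl2, 25 °C
Reagents that add atoms: tributyltin hydride, CCCC[SnH](CCCC)CCCC
Why: Ruthenium-catalysed trans-hydrostannation of an internal alkyne; the free hydroxyl hydrogen-bonds to the chloride ligand and steers tin to the proximal carbon, and trans addition places tin cis to the CH2OTBS group.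

Step 11
Reactants: 14 (2Z)-4-[(tert-butyldimethylsilyl)oxy]-2-(tributylstannyl)but-2-en-1-ol
Product: 15 (2Z)-4-[(tert-butyldimethylsilyl)oxy]-2-iodobut-2-en-1-ol
Conditions: I2 (1.05 equiv), CH2Cl2, 0 °C
Reagents that add atoms: iodine, II
Why: Iododestannylation of an alkenylstannane, which proceeds with retention of olefin geometry.

Step 12
Reactants: 15 (2Z)-4-[(tert-butyldimethylsilyl)oxy]-2-iodobut-2-en-1-ol
Product: 16 (2E)-4-[(tert-butyldimethylsilyl)oxy]-2-[(4,4,5,5-tetramethyl-1,3,2-dioxaborolan-2-yl)methyl]but-2-en-1-ol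
Conditions: CH2(Bpin)2 (1.3 equiv), Pd[P(t-Bu)3]2 (5 mol%), KOH (aq), 1,4-dioxane, 25 °C
Reagents that add atoms: bis(pinacolato)borylmethane, CC1(C)OB(CB2OC(C)(C)C(C)(C)O2)OC1(C)C
Why: Suzuki–Miyaura coupling of an alkenyl iodide with a geminal bis(boronate), in which only one boron transmetalates; it gives the allylboronate with retention of geometry, so the CH2Bpin group ends cis to CH2OTBS.

Step 13
Reactants: 16 (2E)-4-[(tert-butyldimethylsilyl)oxy]-2-[(4,4,5,5-tetramethyl-1,3,2-dioxaborolan-2-yl)methyl]but-2-en-1-ol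
Product: 17 (2E)-4-[(tert-butyldimethylsilyl)oxy]-2-[(4,4,5,5-tetramethyl-1,3,2-dioxaborolan-2-yl)methyl]but-2-en-1-yl methyl carbonate
Conditions: ClCO2Me (1.3 equiv), pyridine, CH2Cl2, 0 °C
Reagents that add atoms: methyl chloroformate, COC(=O)Cl
Why: Acylation of the primary allylic alcohol to the carbonate installs the leaving group for the later allylpalladium ionisation; pinacol allylboronates tolerate these conditions.

Step 14
Reactants: 12 ArA–CHO; 17 (2E)-4-[(tert-butyldimethylsilyl)oxy]-2-[(4,4,5,5-tetramethyl-1,3,2-dioxaborolan-2-yl)methyl]but-2-en-1-yl methyl carbonate (1.1 equiv)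
Product: 19 (2R,3R)-2-ArA-3-{[(tert-butyldimethylsilyl)oxy]methyl}-4-methylideneoxolane (2,3-cis), via O-boryl homoallylic ether 18 (not isolated)
Conditions: (R)-TRIP (5 mol%), 4 Å MS, PhMe, −30 → 25 °C; then Pd(PPh3)4 (5 mol%), THF, 25 → 40 °C
Reagents that add atoms: none
Why: The chiral phosphoric acid activates the pinacol boronate by hydrogen bonding, and aldehyde 12 is allylated at the γ-carbon of 17 through a closed six-membered chair transition state (the known catalytic asymmetric allylboration of aryl aldehydes), giving O-boryl ether 18 in which the alkene has moved next to the CH2OCO2Me group. Zerovalent palladium then ionises the allylic carbonate with loss of CO2, the methoxide set free binds boron, and the released benzylic alkoxide attacks a CH2 terminus of the 2-substituted η3-allylpalladium; this is a Tsuji–Trost etherification and the same closing event as in trimethylenemethane [3+2] cycloadditions to aldehydes. The oxolane closes in 5-exo mode by O1–C5 bond formation, with the central allyl carbon becoming ring C4 and keeping an exocyclic methylene. C2 is set by the catalyst (attack on the Re face of the aldehyde) and C3 by the reagent geometry: the CH2OTBS group cis to CH2B sits axial in the chair and gives the syn adduct, which is the 2,3-cis oxolane. The step needs γ- over α-allylation, one aldehyde face, and cyclisation over intermolecular capture; the closed boron transition state, the fixed olefin geometry of 17 and intramolecularity secure these, and because the two allyl termini are identical CH2 groups the ring closure has no regiochemical choice. The benzylic C2–O bond is not broken after it forms, so the less stable 2,3-cis arrangement has no path to the trans isomer.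

Step 15
Reactants: 19 (2R,3R)-2-ArA-3-{[(tert-butyldimethylsilyl)oxy]methyl}-4-methylideneoxolane
Product: 20 (3R,6R,7R)-6-ArA-7-{[(tert-butyldimethylsilyl)oxy]methyl}-1,5-dioxaspiro[2.4]heptane
Conditions: mCPBA, NaHCO3, CH2Cl2, 0 °C
Reagents that add atoms: 3-chloroperoxybenzoic acid, OOC(=O)c1cccc(Cl)c1
Why: Prilezhaev epoxidation of the exocyclic 1,1-disubstituted alkene; the peracid should approach from the face opposite the cis-disposed C2 aryl and C3 CH2OTBS groups, so the new C–O bond at the spiro carbon is trans to both, and the buffer protects the acid-labile oxirane and benzylic ethers.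

Step 16
Reactants: 4 4-bromo-2-methoxyphenol
Product: 21 (4-bromo-2-methoxyphenoxy)tri(propan-2-yl)silane
Conditions: TIPSCl, imidazole, DMF, 25 °C
Reagents that add atoms: chlorotri(propan-2-yl)silane (TIPSCl), CC(C)[Si](Cl)(C(C)C)C(C)C
Why: Phenol silylation gives an aryl bromide that can be turned into a Grignard reagent without a free OH.

Step 17
Reactants: 20 (3R,6R,7R)-6-ArA-7-{[(tert-butyldimethylsilyl)oxy]methyl}-1,5-dioxaspiro[2.4]heptane; 21 (4-bromo-2-methoxyphenoxy)tri(propan-2-yl)silane (2.5 equiv)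
Product: 23 (3S,4R,5R)-5-ArA-4-{[(tert-butyldimethylsilyl)oxy]methyl}-3-({3-methoxy-4-[(triisopropylsilyl)oxy]phenyl}methyl)oxolan-3-ol, via arylmagnesium bromide 22 (not isolated)
Conditions: Mg, THF, 40 °C; then CuI (10 mol%), 20, THF, −40 → 0 °C; aq. NH4Cl
Reagents that add atoms: none
Why: Copper-catalysed SN2 opening of the 2,2-disubstituted oxirane by the aryl Grignard reagent at the unsubstituted CH2; the carbinol stereocentre is not involved, so the hydroxyl stays trans and the new arylmethyl group cis to the CH2OTBS group.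

Step 18
Reactants: 23 (3S,4R,5R)-5-ArA-4-{[(tert-butyldimethylsilyl)oxy]methyl}-3-({3-methoxy-4-[(triisopropylsilyl)oxy]phenyl}methyl)oxolan-3-ol
Product: 24 (3S,4R,5R)-5-[(2R,3R)-3-(hydroxymethyl)-2-(4-hydroxy-3-methoxyphenyl)-7-methoxy-2,3-dihydro-1-benzofuran-5-yl]-3-[(4-hydroxy-3-methoxyphenyl)methyl]-4-(hydroxymethyl)oxolan-3-ol (CNP0284796.1)
Conditions: TBAF (6 equiv), AcOH (6 equiv), THF, 0 → 25 °C
Reagents that add atoms: none
Why: Fluoride cleavage of the two aryl and two primary alkyl silyl ethers; acetic acid buffering keeps the freed 4-hydroxyphenyl groups from expelling the para-benzylic ethers as quinone methides and avoids acid that would epimerise the cis benzylic centres.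

**Compound list**

1 | vanillin (4-hydroxy-3-methoxybenzaldehyde) | COc1cc(C=O)ccc1O | starting material
2 | 3-methoxy-4-[(triisopropylsilyl)oxy]benzaldehyde | COc1cc(C=O)ccc1O[Si](C(C)C)(C(C)C)C(C)C | intermediate
3 | {3-methoxy-4-[(triisopropylsilyl)oxy]phenyl}methanol | COc1cc(CO)ccc1O[Si](C(C)C)(C(C)C)C(C)C | intermediate
4 | 4-bromo-2-methoxyphenol | COc1cc(Br)ccc1O | starting material
5 | 4-bromo-2-iodo-6-methoxyphenol | COc1cc(Br)cc(I)c1O | intermediate
6 | 5-bromo-1-iodo-3-methoxy-2-({3-methoxy-4-[(triisopropylsilyl)oxy]phenyl}methoxy)benzene | COc1cc(Br)cc(I)c1OCc1ccc(O[Si](C(C)C)(C(C)C)C(C)C)c(OC)c1 | intermediate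
7 | ethyl 2-[5-bromo-3-methoxy-2-({3-methoxy-4-[(triisopropylsilyl)oxy]phenyl}methoxy)phenyl]-2-diazoacetate | CCOC(=O)C(=[N+]=[N-])c1cc(Br)cc(OC)c1OCc1ccc(O[Si](C(C)C)(C(C)C)C(C)C)c(OC)c1 | intermediate
8 | ethyl (2R,3S)-5-bromo-7-methoxy-2-{3-methoxy-4-[(triisopropylsilyl)oxy]phenyl}-2,3-dihydro-1-benzofuran-3-carboxylate (2,3-cis) | Brc1cc(OC)c2c(c1)[C@H](C(=O)OCC)[C@H](c1ccc(O[Si](C(C)C)(C(C)C)C(C)C)c(OC)c1)O2 | intermediate
9 | [(2R,3R)-5-bromo-7-methoxy-2-{3-methoxy-4-[(triisopropylsilyl)oxy]phenyl}-2,3-dihydro-1-benzofuran-3-yl]methanol (2,3-cis) | Brc1cc(OC)c2c(c1)[C@H](CO)[C@H](c1ccc(O[Si](C(C)C)(C(C)C)C(C)C)c(OC)c1)O2 | intermediate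
10 | (2R,3R)-5-bromo-3-{[(tert-butyldimethylsilyl)oxy]methyl}-7-methoxy-2-{3-methoxy-4-[(triisopropylsilyl)oxy]phenyl}-2,3-dihydro-1-benzofuran | Brc1cc(OC)c2c(c1)[C@H](CO[Si](C)(C)C(C)(C)C)[C@H](c1ccc(O[Si](C(C)C)(C(C)C)C(C)C)c(OC)c1)O2 | intermediate
11 | [(2R,3R)-3-{[(tert-butyldimethylsilyl)oxy]methyl}-7-methoxy-2-{3-methoxy-4-[(triisopropylsilyl)oxy]phenyl}-2,3-dihydro-1-benzofuran-5-yl]lithium (ArA–Li) | [Li]c1cc(OC)c2c(c1)[C@H](CO[Si](C)(C)C(C)(C)C)[C@H](c1ccc(O[Si](C(C)C)(C(C)C)C(C)C)c(OC)c1)O2 | intermediate (not isolated)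
12 | (2R,3R)-3-{[(tert-butyldimethylsilyl)oxy]methyl}-7-methoxy-2-{3-methoxy-4-[(triisopropylsilyl)oxy]phenyl}-2,3-dihydro-1-benzofuran-5-carbaldehyde (ArA–CHO) | O=Cc1cc(OC)c2c(c1)[C@H](CO[Si](C)(C)C(C)(C)C)[C@H](c1ccc(O[Si](C(C)C)(C(C)C)C(C)C)c(OC)c1)O2 | intermediate
13 | 4-[(tert-butyldimethylsilyl)oxy]but-2-yn-1-ol | OCC#CCO[Si](C)(C)C(C)(C)C | starting material
14 | (2Z)-4-[(tert-butyldimethylsilyl)oxy]-2-(tributylstannyl)but-2-en-1-ol | OC/C([Sn](CCCC)(CCCC)CCCC)=C/CO[Si](C)(C)C(C)(C)C | intermediate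
15 | (2Z)-4-[(tert-butyldimethylsilyl)oxy]-2-iodobut-2-en-1-ol | OC/C(I)=C/CO[Si](C)(C)C(C)(C)C | intermediate
16 | (2E)-4-[(tert-butyldimethylsilyl)oxy]-2-[(4,4,5,5-tetramethyl-1,3,2-dioxaborolan-2-yl)methyl]but-2-en-1-ol | OC/C(CB1OC(C)(C)C(C)(C)O1)=C/CO[Si](C)(C)C(C)(C)C | intermediate
17 | (2E)-4-[(tert-butyldimethylsilyl)oxy]-2-[(4,4,5,5-tetramethyl-1,3,2-dioxaborolan-2-yl)methyl]but-2-en-1-yl methyl carbonate | COC(=O)OC/C(CB1OC(C)(C)C(C)(C)O1)=C/CO[Si](C)(C)C(C)(C)C | intermediate
18 | methyl [(3R,4R)-4-ArA-3-{[(tert-butyldimethylsilyl)oxy]methyl}-2-methylidene-4-[(4,4,5,5-tetramethyl-1,3,2-dioxaborolan-2-yl)oxy]butyl] carbonate | CC1(C)OB(O[C@@H](c2cc(OC)c3c(c2)[C@H](CO[Si](C)(C)C(C)(C)C)[C@H](c2ccc(O[Si](C(C)C)(C(C)C)C(C)C)c(OC)c2)O3)[C@@H](CO[Si](C)(C)C(C)(C)C)C(=C)COC(=O)OC)OC1(C)C | intermediate (not isolated)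
19 | (2R,3R)-2-ArA-3-{[(tert-butyldimethylsilyl)oxy]methyl}-4-methylideneoxolane (aryl and CH2OTBS cis) | C=C1CO[C@@H](c2cc(OC)c3c(c2)[C@H](CO[Si](C)(C)C(C)(C)C)[C@H](c2ccc(O[Si](C(C)C)(C(C)C)C(C)C)c(OC)c2)O3)[C@H]1CO[Si](C)(C)C(C)(C)C | intermediate
20 | (3R,6R,7R)-6-ArA-7-{[(tert-butyldimethylsilyl)oxy]methyl}-1,5-dioxaspiro[2.4]heptane (oxirane oxygen trans to CH2OTBS and aryl) | C1O[C@@]12CO[C@@H](c3cc(OC)c4c(c3)[C@H](CO[Si](C)(C)C(C)(C)C)[C@H](c3ccc(O[Si](C(C)C)(C(C)C)C(C)C)c(OC)c3)O4)[C@H]2CO[Si](C)(C)C(C)(C)C | intermediate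
21 | (4-bromo-2-methoxyphenoxy)tri(propan-2-yl)silane | COc1cc(Br)ccc1O[Si](C(C)C)(C(C)C)C(C)C | intermediate
22 | {3-methoxy-4-[(triisopropylsilyl)oxy]phenyl}magnesium bromide | COc1cc([Mg]Br)ccc1O[Si](C(C)C)(C(C)C)C(C)C | intermediate (not isolated)
23 | (3S,4R,5R)-5-ArA-4-{[(tert-butyldimethylsilyl)oxy]methyl}-3-({3-methoxy-4-[(triisopropylsilyl)oxy]phenyl}methyl)oxolan-3-ol | COc1cc(C[C@@]2(O)CO[C@@H](c3cc(OC)c4c(c3)[C@H](CO[Si](C)(C)C(C)(C)C)[C@H](c3ccc(O[Si](C(C)C)(C(C)C)C(C)C)c(OC)c3)O4)[C@H]2CO[Si](C)(C)C(C)(C)C)ccc1O[Si](C(C)C)(C(C)C)C(C)C | intermediate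
24 | (3S,4R,5R)-5-[(2R,3R)-3-(hydroxymethyl)-2-(4-hydroxy-3-methoxyphenyl)-7-methoxy-2,3-dihydro-1-benzofuran-5-yl]-3-[(4-hydroxy-3-methoxyphenyl)methyl]-4-(hydroxymethyl)oxolan-3-ol (CNP0284796.1) | COc1cc(C[C@@]2(O)CO[C@@H](c3cc(OC)c4c(c3)[C@H](CO)[C@H](c3ccc(O)c(OC)c3)O4)[C@H]2CO)ccc1O | target

**Step count and risks**

Total step count: 18. Longest linear sequence: 12 steps (1, 2, 4, 5, 6, 7, 8, 9, 14, 15, 17, 18).

Steps most likely to fail:

Step 14. The allylboration of the electron-rich aldehyde by the trisubstituted pinacol boronate may be slow or only partly face-selective. In the second stage the O-boryl alkoxide may fail to attack the allylpalladium unit, which could instead lose a β-hydrogen to give a diene. The fallback sets out from 12 and 17. Only the allylboration is run and worked up with aqueous NaHCO3 to the free homoallylic alcohol carbonate F1; here any isomer from incomplete facial control is a diastereomer and can be separated. i-Bu2AlH at −78 °C cleaves the carbonate to the 1,4-diol F2. Mitsunobu cyclodehydration (PPh3, DIAD, THF) then activates the primary allylic hydroxyl, and the benzylic hydroxyl displaces it in an SN2 5-exo-tet closure. This forms the same O–CH2 bond without palladium and without touching the benzylic centre, and comes back to the route at 19.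

Step 6. The carbenoid may be diverted to an oxonium ylide with benzyl shift, and enantio- or cis-selectivity may erode on this more electron-rich, ortho-methoxy-flanked substrate. The fallback replaces catalyst control of purity by a covalent resolution. It sets out from 9 obtained in insufficient isomeric purity. Esterification with (S)-2-methoxy-2-phenylacetic acid (DCC, DMAP, CH2Cl2) gives the mandelate-type ester F3 together with its diastereomers, which are separated by chromatography or crystallisation. Cleavage of pure F3 with i-Bu2AlH at −78 °C comes back to the route at 9.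

Step 15. Facial selectivity of peracid attack on the exocyclic alkene may be insufficient, and the spiro-oxirane may open or rearrange under the acidic by-product. The fallback sets out from 19. Dihydroxylation with OsO4 (cat.) and N-methylmorpholine N-oxide in acetone/H2O, using a bulkier reagent that attacks the same open face, gives the diol F4, whose minor diastereomer can be removed. Bu2SnO-catalysed tosylation (TsCl, Et3N) of the primary hydroxyl gives the monotosylate F5. NaH in THF closes the oxirane by attack of the tertiary alkoxide on the CH2OTs carbon, with the carbinol configuration unchanged, and comes back to the route at 20.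

Further compounds

F1 | step 14 | methyl [(3R,4R)-4-ArA-4-hydroxy-3-{[(tert-butyldimethylsilyl)oxy]methyl}-2-methylidenebutyl] carbonate | O[C@@H](c1cc(OC)c2c(c1)[C@H](CO[Si](C)(C)C(C)(C)C)[C@H](c1ccc(O[Si](C(C)C)(C(C)C)C(C)C)c(OC)c1)O2)[C@@H](CO[Si](C)(C)C(C)(C)C)C(=C)COC(=O)OC
F2 | step 14 | (3R,4R)-4-ArA-3-{[(tert-butyldimethylsilyl)oxy]methyl}-2-methylidenebutane-1,4-diol | O[C@@H](c1cc(OC)c2c(c1)[C@H](CO[Si](C)(C)C(C)(C)C)[C@H](c1ccc(O[Si](C(C)C)(C(C)C)C(C)C)c(OC)c1)O2)[C@@H](CO[Si](C)(C)C(C)(C)C)C(=C)CO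
F3 | step 6 | [(2R,3R)-5-bromo-7-methoxy-2-{3-methoxy-4-[(triisopropylsilyl)oxy]phenyl}-2,3-dihydro-1-benzofuran-3-yl]methyl (2S)-2-methoxy-2-phenylacetate | Brc1cc(OC)c2c(c1)[C@H](COC(=O)[C@@H](OC)c1ccccc1)[C@H](c1ccc(O[Si](C(C)C)(C(C)C)C(C)C)c(OC)c1)O2
F4 | step 15 | (3R,4R,5R)-5-ArA-4-{[(tert-butyldimethylsilyl)oxy]methyl}-3-(hydroxymethyl)oxolan-3-ol (tertiary OH trans to CH2OTBS) | OC[C@@]1(O)CO[C@@H](c2cc(OC)c3c(c2)[C@H](CO[Si](C)(C)C(C)(C)C)[C@H](c2ccc(O[Si](C(C)C)(C(C)C)C(C)C)c(OC)c2)O3)[C@H]1CO[Si](C)(C)C(C)(C)C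
F5 | step 15 | [(3S,4R,5R)-5-ArA-4-{[(tert-butyldimethylsilyl)oxy]methyl}-3-hydroxyoxolan-3-yl]methyl 4-methylbenzenesulfonate | Cc1ccc(cc1)S(=O)(=O)OC[C@@]2(O)CO[C@@H](c3cc(OC)c4c(c3)[C@H](CO[Si](C)(C)C(C)(C)C)[C@H](c3ccc(O[Si](C(C)C)(C(C)C)C(C)C)c(OC)c3)O4)[C@H]2CO[Si](C)(C)C(C)(C)C
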